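Contortin is a C2-symmetric 2,2'-biphenol made of two identical hexasubstituted benzene rings A and A'. The one disconnection of weight is the biaryl axis, which halves the molecule into two molecules of 1-(6-hydroxy-2,4-dimethoxy-3-methylphenyl)ethanone, joined in the last step by anodic dehydrogenative homocoupling.
Enabling feature (monomer numbering: C1 acetyl, C2 OMe, C3 Me, C4 OMe, C5 H, C6 OH): C5-H is the only ring C-H, ortho to the C6 hydroxyl, ortho to the C4 methoxy and para to the C2 methoxy group. The other spin-bearing carbons of the phenoxyl radical, C1 and C3, are blocked by acetyl and methyl, so only the C5-C5' bond can form and persist, and the product has no ring C-H left for further coupling.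
Monomer: acetylation/Fries rearrangement of the symmetric 3,5-dimethoxy-4-methylphenol (para position blocked, ortho positions equivalent). Phenol: sterically controlled C-H borylation and oxidation of 2,6-dimethoxytoluene.
No ring is constructed: rings A and A' both come from 2,6-dimethoxytoluene, and no protecting group, halogen or tether is needed.

Key step: step 4

Assumption: the target is drawn without a configuration at the tetra-ortho-substituted biaryl axis, so the racemic biaryl is taken as the target.

Step 1
Reactants: 1 2,6-dimethoxytoluene
Product: 2 2-(3,5-dimethoxy-4-methylphenyl)-4,4,5,5-tetramethyl-1,3,2-dioxaborolane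
Conditions: B2pin2 (1.0 equiv), [Ir(OMe)(cod)]2 (1.5 mol%), dtbpy (3 mol%), THF, 80 °C
Reagents that add atoms: bis(pinacolato)diboron, CC1(C)OB(OC1(C)C)B1OC(C)(C)C(C)(C)O1
Why: Iridium-catalysed aromatic C-H borylation is governed by sterics and spares C-H bonds next to a substituent, so in the 1,2,3-trisubstituted arene 1 only C4-H, which lies between two hydrogens and para to the methyl group, should be borylated.

Step 2
Reactants: 2 2-(3,5-dimethoxy-4-methylphenyl)-4,4,5,5-tetramethyl-1,3,2-dioxaborolane
Product: 3 3,5-dimethoxy-4-methylphenol
Conditions: 30% aq. H2O2 (1.2 equiv), NaOH (1 equiv), THF-H2O, 0 °C to rt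
Reagents that add atoms: hydrogen peroxide, OO
Why: Ipso-hydroxylation of an arylboronate: hydroperoxide adds to boron, the aryl group migrates from boron to oxygen and the borate ester is hydrolysed, so the oxygen ends up exactly where the boron was.

Step 3
Reactants: 3 3,5-dimethoxy-4-methylphenol
Product: 6 1-(6-hydroxy-2,4-dimethoxy-3-methylphenyl)ethanone, via aryl acetate 4 (not isolated), via difluoroboron chelate 5 (not isolated)
Conditions: Ac2O (1.1 equiv), BF3·OEt2 (3 equiv), neat, 0 °C then 80 °C; then aq. NaOAc, 50 °C
Reagents that add atoms: acetic anhydride, CC(=O)OC(C)=O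
Why: O-Acetylation followed by BF3-promoted Fries rearrangement (Friedel-Crafts acylation) can give only one ketone, because the position para to the oxygen carries the methyl group and the two ortho positions of the symmetric ring are equivalent, and chelate 5 deactivates the ring against a second acylation until it is hydrolysed at work-up.

Step 4
Reactants: 6 1-(6-hydroxy-2,4-dimethoxy-3-methylphenyl)ethanone (two molecules)
Product: 9 contortin, via phenoxyl radical 7 (not isolated), via dienone tautomer 8 (not isolated)
Conditions: constant current, undivided cell, boron-doped diamond (BDD) anode, Pt cathode, 5 mA cm-2, 1.1 F mol-1, MeBu3N O3SOMe (0.1 M), HFIP, 6 at 0.4 M, 40 °C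
Reagents that add atoms: none
Why: At the BDD anode the HFIP-solvated phenol 6 loses one electron and the phenolic proton to give phenoxyl radical 7 (spin on O, C1, C3 and C5), which bonds through C5 to C5 of a second molecule of 6; loss of the second electron and proton gives dienone tautomer 8, enolisation restores both aromatic rings, and the protons are reduced to H2 at the Pt cathode, whose low hydrogen overpotential spares the ketones. The closest known reaction type is the anodic dehydrogenative ortho,ortho-homocoupling of alkyl- and alkoxy-substituted phenols, including phenols that carry acyl groups, to 2,2'-biphenols on BDD in HFIP. No ring is closed and no stereocentre remains: the sp3 carbon of 8 is erased on tautomerisation, and the axis forms as the racemate because nothing chiral is present. The step needs C-C over C-O coupling and C5 over C1 or C3: C5-H is the only ring C-H and is activated by the ortho hydroxyl, the ortho methoxy and the para methoxy group, bonds made at the acetyl-bearing C1 or the methyl-bearing C3 cannot rearomatise, and the oxygen is tied up in hydrogen bonds to the acetyl group and to HFIP. Oligomerisation is excluded because 9 has no ring C-H left, its two nearly orthogonal rings should be no easier to oxidise than 6, and the charge is held near the theoretical amount with recovery of unreacted 6. One operation thus doubles the skeleton and makes the most hindered bond of the target, between two hexasubstituted rings, without halogen, metal reagent or protecting group.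

Compound list
1 | 2,6-dimethoxytoluene (1,3-dimethoxy-2-methylbenzene) | COc1cccc(OC)c1C | starting material
2 | 2-(3,5-dimethoxy-4-methylphenyl)-4,4,5,5-tetramethyl-1,3,2-dioxaborolane | COc1cc(B2OC(C)(C)C(C)(C)O2)cc(OC)c1C | intermediate
3 | 3,5-dimethoxy-4-methylphenol | COc1cc(O)cc(OC)c1C | intermediate
4 | 3,5-dimethoxy-4-methylphenyl acetate (not isolated) | COc1cc(OC(C)=O)cc(OC)c1C | intermediate
5 | difluoroboron chelate of 6, boron bound to the phenolate and carbonyl oxygens (not isolated) | CC1=[O+][B-](F)(F)Oc2cc(OC)c(C)c(OC)c12 | intermediate
6 | 1-(6-hydroxy-2,4-dimethoxy-3-methylphenyl)ethanone | COc1c(C)c(OC)cc(O)c1C(C)=O | intermediate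
7 | 2-acetyl-3,5-dimethoxy-4-methylphenoxyl radical (not isolated) | COc1c(C)c(OC)cc([O])c1C(C)=O | intermediate
8 | dienone tautomer of 9, one ring as 2-acetyl-6-aryl-3,5-dimethoxy-4-methylcyclohexa-2,4-dien-1-one, transient C6 stereocentre unspecified (not isolated) | CC(=O)C1=C(OC)C(C)=C(OC)C(C1=O)c1c(O)c(C(C)=O)c(OC)c(C)c1OC | intermediate
9 | contortin, 1,1'-(2,2'-dihydroxy-4,4',6,6'-tetramethoxy-5,5'-dimethylbiphenyl-3,3'-diyl)diethanone, racemic at the axis | COc1c(C)c(OC)c(-c2c(O)c(C(C)=O)c(OC)c(C)c2OC)c(O)c1C(C)=O | target

Total step count: 4. Longest linear sequence: 4 steps.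

Steps most likely to fail

Step 4. The chelated phenol may be oxidised only at a high potential. There, two-electron oxidation with proton loss from the para methyl group, solvent capture, loss of a methoxy group or electrode fouling can outrun the sterically demanding C-C bond formation. The fallback replaces the oxidative by a reductive coupling. It sets out from 6 and comes back at 9.
- Iodination at the only ring C-H (NIS, cat. TFA, MeCN, rt) should give 1-(2-hydroxy-3-iodo-4,6-dimethoxy-5-methylphenyl)ethanone F1.
- Benzylation (BnBr, K2CO3, DMF, 60 °C) should give 1-[2-(benzyloxy)-3-iodo-4,6-dimethoxy-5-methylphenyl]ethanone F2.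
- Ullmann homocoupling (activated Cu powder, DMF, 150 °C) should give O,O'-dibenzylcontortin F3.
- Hydrogenolysis (H2, 1 atm, Pd/C, EtOAc) should then release 9.

Step 3. A second acylation at the remaining ring C-H, Lewis-acid cleavage of the methoxy group next to the new carbonyl, or condensation of the methyl ketone with more anhydride may erode the step. The fallback is anionic instead of electrophilic. It sets out from 3 and comes back at 6.
- Protection (MOMCl, i-Pr2NEt, CH2Cl2) should give 1,3-dimethoxy-5-(methoxymethoxy)-2-methylbenzene F4.
- Directed ortho-lithiation between the two oxygen substituents (n-BuLi, THF, 0 °C) should give [2,4-dimethoxy-6-(methoxymethoxy)-3-methylphenyl]lithium F5.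
- Acylation with N-methoxy-N-methylacetamide (-78 °C to rt) should give 1-[2,4-dimethoxy-6-(methoxymethoxy)-3-methylphenyl]ethanone F6.
- Acetal cleavage (HCl, MeOH, 40 °C) should give 6.

Step 1. Turnover may be slow with the electron-rich arene, and site selectivity may erode through borylation next to the small methoxy group. The fallback installs the carbon substituent first and the oxygen last. It sets out from 1 and comes back at 6, bypassing 2 to 5.
- Friedel-Crafts acetylation at the position ortho and para to the methoxy groups (AcCl, SnCl4, CH2Cl2, 0 °C) should give 1-(2,4-dimethoxy-3-methylphenyl)ethanone F7.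
- Ketone-directed ortho C-H oxygenation at the only ortho C-H (Pd(OAc)2 5 mol%, K2S2O8, TFA/TFAA, 50 °C) should give 2-acetyl-3,5-dimethoxy-4-methylphenyl trifluoroacetate F8.
- Aqueous work-up hydrolyses this ester to 6.

Further compounds
F1 | step 4 | 1-(2-hydroxy-3-iodo-4,6-dimethoxy-5-methylphenyl)ethanone | COc1c(C)c(OC)c(I)c(O)c1C(C)=O
F2 | step 4 | 1-[2-(benzyloxy)-3-iodo-4,6-dimethoxy-5-methylphenyl]ethanone | COc1c(C)c(OC)c(I)c(OCc2ccccc2)c1C(C)=O
F3 | step 4 | O,O'-dibenzylcontortin | COc1c(C)c(OC)c(-c2c(OCc3ccccc3)c(C(C)=O)c(OC)c(C)c2OC)c(OCc2ccccc2)c1C(C)=O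
F4 | step 3 | 1,3-dimethoxy-5-(methoxymethoxy)-2-methylbenzene | COCOc1cc(OC)c(C)c(OC)c1
F5 | step 3 | [2,4-dimethoxy-6-(methoxymethoxy)-3-methylphenyl]lithium | [Li]c1c(OCOC)cc(OC)c(C)c1OC
F6 | step 3 | 1-[2,4-dimethoxy-6-(methoxymethoxy)-3-methylphenyl]ethanone | COCOc1cc(OC)c(C)c(OC)c1C(C)=O
F7 | step 1 | 1-(2,4-dimethoxy-3-methylphenyl)ethanone | COc1ccc(C(C)=O)c(OC)c1C
F8 | step 1 | 2-acetyl-3,5-dimethoxy-4-methylphenyl trifluoroacetate | COc1cc(OC(=O)C(F)(F)F)c(C(C)=O)c(OC)c1C
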